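The readings are simulated with made-up constants, noise included.

Divide first. In this flask 30% of the two substrates together is 16.2 mM, and on 54 µM of free catalyst that makes N = 300 turnovers, whichever hand reacts.

the same everywhere: left-handed substrate 27 mM; right-handed substrate 27 mM; free catalyst 54 µM
- Thursday's: reagent 42 mM; run made earlier
- Sunday's: reagent 65 mM; run made earlier
- flask: reagent 29.7 mM

| run | time / h | left-handed product / % |
|---|---|---|
| Thursday's | 2.00 | 6.0 |
| Thursday's | 4.00 | 10.6 |
| Thursday's | 5.00 | 12.6 |
| Thursday's | 8.00 | 15.3 |
| Thursday's | 10.0 | 18.3 |
| Sunday's | 2.00 | 8.9 |
| Sunday's | 4.00 | 16.0 |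
| Sunday's | 5.00 | 18.0 |
| Sunday's | 8.00 | 22.5 |
| Sunday's | 10.0 | 26.0 |

(scatter of a reading: 1 percentage point)

- free catalyst is single-handed; left-handed substrate and right-handed substrate are mirror images of each other, charged as a racemate, each of them at the stated concentration

* apparent order in reagent when 30% of the left-handed substrate and right-handed substrate together are converted (percent change of the rate of making left-handed product for one percent more reagent charged)

Bench note: the flask holds 29.7 mM of reagent, the limiting reagent, since that is less than the two substrates together. We assume one reagent per turnover, so at N it holds 13.5 mM. Reading Sunday's against Thursday's at 10.0 h, reagent up 1.55-fold gave 1.42 times the product, so we take the rate as roughly proportional to reagent. Then the depletion order, n, the reagent charged over the reagent left after N turnovers, is 2.20. So measure the reagent charge with care: with conversion held at N turnovers, one percent more reagent charged moves the rate about n percent. We commit to a little above n. The forecast says 3.5, on the grounds that “more reagent also reaches 30% sooner” with more catalyst alive.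

The flask gives 2.4, which is 0.239 above n, and by 15.0 h spent catalyst stands at 17.8% of the catalyst charged.

    reagent + free catalyst + right-handed substrate → free catalyst + right-handed product (k = 11.0 M⁻² s⁻¹)
    reagent + free catalyst + left-handed substrate → free catalyst + left-handed product (k = 29.0 M⁻² s⁻¹)
    2 free catalyst → spent catalyst (k = 0.550 M⁻¹ s⁻¹)
    2 free catalyst ⇌ resting dimer (K = 1.30 × 10⁵ M⁻¹, k = 13.0 M⁻¹ s⁻¹)

On Sunday's charge of 65 mM reagent, the same 300 turnovers leave 48.8 mM, a depletion order of 1.33.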